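A small charge of substrate and a larger one come to rest at different shares, as delta and gamma show, and the flask asked about holds the largest charge of the three.

| setting | delta | gamma | flask |
|---|---|---|---|
| substrate | 1.1 M | 1.7 M | 2.2 M |
| remark | run made earlier | run made earlier |  |
| time |  |  | 25 min |

- delta (time / min: substrate / %, target / %): 3.00: 32.2, 32.5; 6.00: 32.1, 32.8; 10.0: 32.4, 32.3; 12.0: 32.9, 33.7; 15.0: 33.1, 32.5; 20.0: 32.5, 32.6
- gamma (time / min: substrate / %, target / %): 1.33: 27.7, 35.2; 4.00: 28.1, 35.9; 8.00: 26.8, 36.5; 10.0: 27.1, 35.2; 15.0: 27.7, 36.5; 20.0: 26.9, 35.2

(standard deviation of a reading: 0.5 percentage points)

- percentages count the substrate that a species holds: one target or isomer of the product counts as two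
- candidate steps: 2 substrate <-> target; target <-> isomer of the product; substrate <-> dormant form
- the reaction counts as stopped when no species that holds the substrate changes by six tenths of a point or more over the second half of the time
- what has gone from substrate into another species counts as reacted, even if it can come back

* the state of affairs at 25 min: stopped, and by what, or still going (it is still moving / all of the substrate has reacted / forward and back rates have come level)
* part of the substrate gone at 25 min
* the target standing at 25 min, as a percentage of the substrate charged
* the isomer of the product standing at 25 min, as a percentage of the substrate charged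

Both earlier runs stay flat from their first readings, at 3.00 min and 1.33 min, yet at different levels: delta keeps substrate 32.5 % and target 32.7 %, gamma 27.4 % and 35.8 %. Since a target percentage counts double, c_target is half that share of the charge, and c_target over c_substrate squared reads 1.41 M⁻¹ in delta and 1.40 M⁻¹ in gamma; their mean is the pairing quotient K, 1.40 M⁻¹, an equilibrium constant as read. Whatever is neither substrate nor target stands at about 1.05 times the target. With x the substrate share and c the charge, my own balance is:

x + N·x·x = 1, with N = 2·K·c·(1 + 1.05)

At small N, x tends to 1; at large N, to 1/√N. The exact root joins both ends:

N = 12.6, against 9.77 for gamma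

x = (√(1 + 4N) − 1)/(2N) = 24.4 %, where the large-N end alone gives 28.2 %

The flask's larger N therefore leaves it a smaller share of its charge as substrate than gamma keeps, and gamma lay flat by a time much shorter than the flask's 25 min, so the flask should rest at balance. My reckoning gives 75.6 % gone and target 36.9 %, with isomer and dormant form lumped.

The forecast says forward and back rates have come level, with 75.4 % gone (74.4 % to 76.4 %), target 37.4 % (36.4 % to 38.3 %) and isomer 34.8 % (33.2 % to 36.4 %): “Equilibrium should come within minutes at this higher concentration”. Its target stands above mine.

The flask gives forward and back rates have come level, with 75.3 % gone, target 37.7 % and isomer 32.4 %.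

    2 substrate ⇌ target (K = 1.40 M⁻¹, k = 0.0650 M⁻¹ s⁻¹)
    target ⇌ isomer of the product (K = 0.860, k = 0.0880 s⁻¹)
    substrate ⇌ dormant form (K = 0.210, k = 0.0250 s⁻¹)

In the flask, the half-life of target by its loss to the isomer, forward rate alone, is 0.13 min, far shorter than the 25 min allowed, and substrate stands at 24.7 % after 2.50 min as after 25.0 min. In the flask, backward turnover of the making of target is 97 % of the forward one, the mark of thermodynamic control. K applied to the 25 % of substrate left gives target 37.8 % against 37.7 %, and in the neighbouring flask charged with 0.88 M, the 35 % left gives 30.9 % against a simulated 30.8 %.

The earlier runs and the new flask were generated by integration on assumed constants.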